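## Structural features

The target has three rings in two units: a fully substituted 4-hydroxy-2-pyrone (6-ethyl, 5-methyl) and a 2,2-dimethyl-2H-chromene whose benzene ring is a phloroglucinol nucleus. One CH2 group joins them, running from pyrone C3 to chromene C6, between the phenols at C5 and C7. The benzene ring is hexasubstituted: C4a and C8a (with O1) belong to the pyran ring, C5 and C7 carry OH, C6 the bridge and C8 the (S)-2-methylbutanoyl group. The only stereocentre is the α-carbon of that aryl ketone. It has no stereogenic neighbour, but it is enolisable and can racemise under acid or base. Fragile sites are the styrene-type C3=C4 bond of the chromene (acid, hydrogenation), the electron-rich phenolic ring (oxidation), the doubly activated bridge CH2 and the pyrone lactone. The real difficulty is regiochemical: three ring oxygens must be told apart so that the pyran oxygen ends up para to the bridge and ortho to the acyl group, and the bridge must join two different nucleophilic rings without symmetric dimers. The key step uses the fact that the pyrone ring (O1, C2, C3, C4, C5, C6) is the sum of a malonyl unit (C2–C3–C4, with the bridge carbon already on C3) and the enolate of a symmetric ketone (C5 with its methyl, C6 with its ethyl, and O1).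

## Logic of the disconnections

19 to 16 and 18 (18 from 17): the aryl–acyl bond C8–C(=O) is cut first. The only stereocentre sits on this chain next to a ketone, so introducing it in the last step means nothing downstream can racemise it. C8 is the only unsubstituted ring carbon of 16, so no regiochemical question arises. The gain is an achiral precursor and a chiral-pool acyl donor. The demand is an electrophilic acylation mild enough for the C3=C4 bond of 16 and for the configuration of 18.

16 to 15: the two O–CH2OMe bonds are restored. This adds no skeletal simplification, but the acetals are what keep the two phenols next to the bridge out of the pyran ring closure. The demand is an acetal cleavage that the chromene survives.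

15 to 12 and 13 (through 14): the pyran ring is cut at C4–C4a and O1–C2. A five-carbon enal supplies C2, C3, C4 and both methyl groups. In 12 the single free phenol lies on the symmetry axis through the bridge carbon, so its two ortho carbons are equivalent and only one chromene can form. The gain is one ring and five carbons. The demand is enough nucleophilicity at the ring carbon and no competition from the pyrone, which is met because every pyrone carbon is substituted.

12 to 11: the O–benzyl bond is restored. The para oxygen must differ from the two ortho oxygens and must stay masked during the enolate chemistry. The demand is a hydrogenolysis that leaves the pyrone intact, placed before any alkene exists.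

11 to 8 and 9 (through 10): the pyrone is cut at C4–C5 and O1–C2. This separates a symmetric five-carbon ketone from a malonyl unit that already carries the bridge and the protected arene, so the unsymmetrical bridge is never made by coupling two nucleophilic rings. The gain is the whole pyrone ring. The demand is C-acylation of the ketone enolate by one carbonyl of 8 only, then closure through oxygen.

8 to 7 to 6: the acyl C–N bond and then the ester are traced back to a cyclic malonate. The two carboxyl groups of 6 are differentiated by ring opening, not by selective hydrolysis. The demand is activation of 7 without decarboxylation or strong acid.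

6 to 3 and 4 (through 5): the bond between the bridge carbon and the malonyl carbon is cut. The bridge carbon is the aldehyde carbon of 3. The gain is a simple aromatic aldehyde and a three-carbon diacid equivalent. The demand is condensation at a hindered, electron-rich aldehyde and a reduction that spares the benzyl ether.

3 to 2 to 1: three O–C bonds of the protecting groups are cut. The demand is selective alkylation of the para oxygen of 1, which is the most acidic and the only one not chelated to the aldehyde.

## Other disconnections considered

Alternative 1: The benzene ring is cut at C8–C8a and C6–C7. In the forward sense 1,1-dimethoxy-3-(trimethylsilyloxy)buta-1,3-diene A3 would add to (S)-1-ethoxy-4-methylhex-1-yn-3-one A2; loss of methanol and desilylation would give (S)-1-(2-ethoxy-4-hydroxy-6-methoxyphenyl)-2-methylbutan-1-one A1.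
- In its favour: the acyl group and its stereocentre would be placed regiospecifically between two oxygens under neutral thermal conditions, with no acylium ion and no Lewis acid. The polarised partners should leave no regiochemical doubt.
- Against it here: A1 lacks the chromene, the bridge and the pyrone. Its free hydroxyl is para to the ketone, whereas the pyran oxygen of the target is the one that A1 carries as a methyl ether. The methyl and ethyl ethers would need boron trihalide-type cleavage next to an enolisable stereocentre. Once both are cleaved the ring is symmetric about the acyl axis, so the differentiation bought by the cycloaddition is lost. The bridge to 6-ethyl-4-hydroxy-5-methyl-2H-pyran-2-one A4 would then need a one-carbon coupling of two nucleophiles, where symmetric dimers can compete.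
- Comparison: on stereochemical safety of the ketone-forming bond this alternative is the better plan, since the chosen route acylates a sensitive chromene with a racemisable acid chloride. On structure it is weaker, because it builds a benzene ring that the chosen plan buys, and leaves the chromene and bridge regiochemistry open. On step economy it should be longer: A2 needs several steps from the chiral acid, and dealkylation is added.

Alternative 2: The ring bond C7–C8 is cut, unfolding the benzene ring to a tetraketide held as 4-hydroxy-6-[(3S)-3-methyl-2-oxopentyl]-2H-pyran-2-one A6. In the forward sense Mg(OMe)2 would open A6 to the magnesium-chelated 3,5,7-trioxo ester; its central methylene would attack the ester carbon (Claisen mode) to give (S)-2-methyl-1-(2,4,6-trihydroxyphenyl)butan-1-one A5.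
- In its favour: it is biomimetic and short, uses no Lewis acid, and fixes the acyl position by construction.
- Against it here: the aldol mode of the same triketo ester would give a resorcylate in place of A5. The stereocentre would pass through a polyanion in basic methanol. A5 is the plain acylphloroglucinol, which a one-step acylation of phloroglucinol would also give. Annulation of A5 to (2S)-1-(5,7-dihydroxy-2,2-dimethyl-2H-chromen-8-yl)-2-methylbutan-1-one A7 would have to choose between the chelated ortho hydroxyl, which the target needs, and the free para hydroxyl. Joining A7 to A4 through a one-carbon electrophile could give symmetric dimers.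
- Comparison: on step economy this alternative is clearly the better plan, at roughly half the step count of the chosen route. On mechanism the two are close relatives: both close a ring from a polyketide-type chain, here through carbon and in the chosen plan through oxygen. On structure the chosen plan is stronger, because symmetry and protecting groups settle every regiochemical question, whereas this alternative leaves two selectivity problems to its last two steps and carries the stereocentre through base and hot amine.

Alternative 3: The pyrone is cut at C3–C4. In the forward sense the enolate of methyl (2Z)-3-({3-[5,7-bis(methoxymethoxy)-2,2-dimethyl-2H-chromen-6-yl]propanoyl}oxy)-2-methylpent-2-enoate A8 would attack its cis methyl ester in a Dieckmann-type closure. The product would be 3-{[5,7-bis(methoxymethoxy)-2,2-dimethyl-2H-chromen-6-yl]methyl}-6-ethyl-4-hydroxy-5-methyl-2H-pyran-2-one A9, which is the same substance as compound 15 of the chosen route.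
- In its favour: the C–C bond forms intramolecularly, so C- versus O-acylation is not at issue. The O1–C2 bond would come from a simple O-acylation of a β-keto ester. The chromene is in place before the pyrone, so no hydrogenolysis and no annulation would be run in the presence of the pyrone.
- Against it here: enol esters under strong base can fragment to a ketene and a β-keto ester enolate, or undergo an O-to-C acyl shift, instead of closing. The Z enol ester must be made selectively. The chromene-bearing arylpropanoic acid needs its own multistep synthesis.
- Comparison: the endgame is equal, since both plans meet at the same late intermediate and share the last two operations. This alternative is better in avoiding the intermolecular C-acylation selectivity and the benzyl ether. It is weaker in the fragmentation risk of its key step and in the longer route to its aryl fragment, whereas the chosen plan uses a trivial symmetric ketone. Step counts should be similar.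

Key step: step 6

Remark on the chemistry: 7, 8 and 10 carry stereocentres and keto–enol forms that vanish when the pyrone ring forms; they are used as mixtures and drawn without configuration.

## Route

Step 1
Reactants: 1 2,4,6-trihydroxybenzaldehyde
Product: 2 4-(benzyloxy)-2,6-dihydroxybenzaldehyde
Conditions: BnBr (1.05 equiv), CsHCO3 (1.1 equiv), MeCN, 60 °C
Reagents that add atoms: benzyl bromide, BrCc1ccccc1
Why: Williamson etherification; the 4-OH is the most acidic hydroxyl and the only one not hydrogen-bonded to the aldehyde, so one equivalent of weak base should alkylate it selectively, and the formyl group disfavours C-alkylation of the ring.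

Step 2
Reactants: 2 4-(benzyloxy)-2,6-dihydroxybenzaldehyde
Product: 3 4-(benzyloxy)-2,6-bis(methoxymethoxy)benzaldehyde
Conditions: NaH (2.5 equiv), MOMCl (2.5 equiv), DMF, 0 °C to rt
Reagents that add atoms: chloromethyl methyl ether, COCCl
Why: O-alkylation of the two chelated phenols as their sodium phenoxides gives the bis-acetal; the aldehyde has no α-hydrogen and tolerates NaH.

Step 3
Reactants: 3 4-(benzyloxy)-2,6-bis(methoxymethoxy)benzaldehyde; 4 2,2-dimethyl-1,3-dioxane-4,6-dione (Meldrum's acid)
Product: 6 5-{[4-(benzyloxy)-2,6-bis(methoxymethoxy)phenyl]methyl}-2,2-dimethyl-1,3-dioxane-4,6-dione, via arylidene Meldrum's acid 5 (not isolated)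
Conditions: L-proline (20 mol %), Hantzsch ester (1.1 equiv), EtOH, rt
Reagents that add atoms: none
Why: Organocatalytic three-component reductive alkylation; proline-mediated Knoevenagel condensation gives the strongly electrophilic arylidene 5, which the Hantzsch ester reduces in situ by hydride transfer before a second molecule of 4 can add. The benzyl ether, which catalytic hydrogenation would cleave, is untouched.

Step 4
Reactants: 6 5-{[4-(benzyloxy)-2,6-bis(methoxymethoxy)phenyl]methyl}-2,2-dimethyl-1,3-dioxane-4,6-dione
Product: 7 2-{[4-(benzyloxy)-2,6-bis(methoxymethoxy)phenyl]methyl}-3-methoxy-3-oxopropanoic acid (racemic)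
Conditions: MeOH–toluene (1:1), reflux
Reagents that add atoms: methanol, CO
Why: Alcoholysis of a 5-monosubstituted Meldrum's acid; methanol opens the cyclic acylal at one carbonyl and acetone is lost, giving the malonic half ester directly with no selective saponification. The temperature stays below that of decarboxylation.

Step 5
Reactants: 7 2-{[4-(benzyloxy)-2,6-bis(methoxymethoxy)phenyl]methyl}-3-methoxy-3-oxopropanoic acid
Product: 8 methyl 2-{[4-(benzyloxy)-2,6-bis(methoxymethoxy)phenyl]methyl}-3-(1H-benzotriazol-1-yl)-3-oxopropanoate (racemic)
Conditions: 1H-benzotriazole (1.1 equiv), DCC (1.1 equiv), CH2Cl2, 0 °C to rt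
Reagents that add atoms: 1H-benzotriazole, c1ccc2[nH]nnc2c1
Why: Carbodiimide coupling of the acid with the N–H of benzotriazole gives the N-acylbenzotriazole, a neutral and storable acyl donor; no acid chloride and no HCl are involved, so the MOM acetals are safe.

Step 6
Reactants: 8 methyl 2-{[4-(benzyloxy)-2,6-bis(methoxymethoxy)phenyl]methyl}-3-(1H-benzotriazol-1-yl)-3-oxopropanoate; 9 3-pentanone
Product: 11 3-{[4-(benzyloxy)-2,6-bis(methoxymethoxy)phenyl]methyl}-6-ethyl-4-hydroxy-5-methyl-2H-pyran-2-one, via triketide ester 10 (not isolated)
Conditions: 9 (5 equiv), MgBr2·OEt2 (3 equiv), i-Pr2NEt (4 equiv), CH2Cl2, 0 °C, slow addition of 8, then rt; then DBU (3 equiv), toluene, 80 °C; aq. citric acid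
Reagents that add atoms: none
Why: Soft enolisation with MgBr2·OEt2 and i-Pr2NEt gives the magnesium enolate of symmetric 9, whose carbon attacks the acylbenzotriazole carbonyl of 8 and expels benzotriazolide, forming pyrone C4–C5 in the magnesium-chelated triketide 10 (closest known type: soft-enolisation C-acylation of ketones by N-acylbenzotriazoles to 1,3-diketones). The malonyl C–H of 8 is more acidic than 9, so part of the acylation is expected to run through the derived methoxycarbonyl ketene, which the same enolate captures at the same carbon to give the same 10; excess 9, excess base and slow addition of 8 are used for this reason. On warming with DBU the enol oxygen of the C5 ketone of 10 adds to the methyl ester carbonyl and methoxide leaves, a 6-exo-trig lactonisation that forms O1–C2 and closes the pyrone ring (closest known type: DBU cyclisation of 3,5-dioxo esters to 4-hydroxy-2-pyrones). No stereocentre is created: the two sp3 centres of 10 become sp2 carbons of the pyrone, and the product rests as the 4-oxidopyrone until acidification. The step needs C- over O-acylation, which magnesium chelation of enolate and acyl donor should secure, and attack at the acylbenzotriazole and not at the ester, which the far better leaving group secures. Enolisation raises no regiochemical issue because 9 is symmetric. Closure must go through oxygen and not carbon; an amine base reaches only the doubly activated C–H positions of 10, so the terminal CH2 that would give a carbocyclic trione stays protonated.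

Step 7
Reactants: 11 3-{[4-(benzyloxy)-2,6-bis(methoxymethoxy)phenyl]methyl}-6-ethyl-4-hydroxy-5-methyl-2H-pyran-2-one
Product: 12 6-ethyl-4-hydroxy-3-{[4-hydroxy-2,6-bis(methoxymethoxy)phenyl]methyl}-5-methyl-2H-pyran-2-one
Conditions: H2 (1 atm), 10% Pd/C, EtOAc, rt
Reagents that add atoms: none
Why: Hydrogenolysis of the aryl benzyl ether; the tetrasubstituted 4-hydroxy-2-pyrone and the MOM acetals should be inert under these conditions, and no alkene is present yet.

Step 8
Reactants: 12 6-ethyl-4-hydroxy-3-{[4-hydroxy-2,6-bis(methoxymethoxy)phenyl]methyl}-5-methyl-2H-pyran-2-one; 13 3-methylbut-2-enal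
Product: 15 3-{[5,7-bis(methoxymethoxy)-2,2-dimethyl-2H-chromen-6-yl]methyl}-6-ethyl-4-hydroxy-5-methyl-2H-pyran-2-one, via ortho-quinone methide 14 (not isolated)
Conditions: 13 (2 equiv), ethylenediammonium diacetate (20 mol %), toluene, reflux
Reagents that add atoms: none
Why: Amine salt-catalysed chromene annulation; the carbon ortho to the free phenol attacks the iminium ion of 13, loss of the amine gives ortho-quinone methide 14, and oxa-6π electrocyclisation closes the pyran ring. The two ortho carbons are equivalent by symmetry, the MOM groups block the other oxygens, and the fully substituted pyrone cannot condense with the enal.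

Step 9
Reactants: 15 3-{[5,7-bis(methoxymethoxy)-2,2-dimethyl-2H-chromen-6-yl]methyl}-6-ethyl-4-hydroxy-5-methyl-2H-pyran-2-one
Product: 16 3-[(5,7-dihydroxy-2,2-dimethyl-2H-chromen-6-yl)methyl]-6-ethyl-4-hydroxy-5-methyl-2H-pyran-2-one
Conditions: HCl (3 M aq., 2 equiv), MeOH, 40 °C, argon
Reagents that add atoms: none
Why: Acid-catalysed transacetalisation of the two aryl MOM ethers to methanol; dilute acid and moderate temperature are chosen to spare the chromene C3=C4 bond, and the electron-rich product is kept under argon and used at once.

Step 10
Reactants: 17 (S)-2-methylbutanoic acid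
Product: 18 (S)-2-methylbutanoyl chloride
Conditions: (COCl)2 (1.2 equiv), DMF (cat.), CH2Cl2, 0 °C to rt; concentrate, use crude
Reagents that add atoms: oxalyl chloride, ClC(=O)C(=O)Cl
Why: Acid chloride formation through the chloroiminium species under cold, base-free conditions, so that no ketene forms and the α-stereocentre is retained.

Step 11
Reactants: 16 3-[(5,7-dihydroxy-2,2-dimethyl-2H-chromen-6-yl)methyl]-6-ethyl-4-hydroxy-5-methyl-2H-pyran-2-one; 18 (S)-2-methylbutanoyl chloride
Product: 19 3-({5,7-dihydroxy-2,2-dimethyl-8-[(2S)-2-methylbutanoyl]-2H-chromen-6-yl}methyl)-6-ethyl-4-hydroxy-5-methyl-2H-pyran-2-one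
Conditions: AlCl3 (4 equiv), CH2Cl2–MeNO2, slow addition of 18 (1.1 equiv), −10 to 0 °C; then ice, 1 M HCl
Reagents that add atoms: none
Why: Friedel–Crafts C-acylation of a phloroglucinol-type nucleus; C8 is the only unsubstituted ring carbon and is activated by O1, 7-OH and 5-OH, so the regiochemistry is fixed, and the fully substituted pyrone can only be O-acylated reversibly. The stereocentre comes unchanged from 17, and slow addition of 18 at low temperature keeps the acylium concentration low, so capture by the arene should outrun racemisation through the ketene.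

## Compound list

1 | 2,4,6-trihydroxybenzaldehyde | O=Cc1c(O)cc(O)cc1O | starting material
2 | 4-(benzyloxy)-2,6-dihydroxybenzaldehyde | O=Cc1c(O)cc(OCc2ccccc2)cc1O | intermediate
3 | 4-(benzyloxy)-2,6-bis(methoxymethoxy)benzaldehyde | O=Cc1c(OCOC)cc(OCc2ccccc2)cc1OCOC | intermediate
4 | 2,2-dimethyl-1,3-dioxane-4,6-dione (Meldrum's acid) | CC1(C)OC(=O)CC(=O)O1 | starting material
5 | 5-{[4-(benzyloxy)-2,6-bis(methoxymethoxy)phenyl]methylidene}-2,2-dimethyl-1,3-dioxane-4,6-dione | CC1(C)OC(=O)C(=Cc2c(OCOC)cc(OCc3ccccc3)cc2OCOC)C(=O)O1 | intermediate (not isolated)
6 | 5-{[4-(benzyloxy)-2,6-bis(methoxymethoxy)phenyl]methyl}-2,2-dimethyl-1,3-dioxane-4,6-dione | CC1(C)OC(=O)C(Cc2c(OCOC)cc(OCc3ccccc3)cc2OCOC)C(=O)O1 | intermediate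
7 | 2-{[4-(benzyloxy)-2,6-bis(methoxymethoxy)phenyl]methyl}-3-methoxy-3-oxopropanoic acid (racemic) | COC(=O)C(Cc1c(OCOC)cc(OCc2ccccc2)cc1OCOC)C(=O)O | intermediate
8 | methyl 2-{[4-(benzyloxy)-2,6-bis(methoxymethoxy)phenyl]methyl}-3-(1H-benzotriazol-1-yl)-3-oxopropanoate (racemic) | COC(=O)C(Cc1c(OCOC)cc(OCc2ccccc2)cc1OCOC)C(=O)n1nnc2ccccc12 | intermediate
9 | 3-pentanone | CCC(=O)CC | starting material
10 | methyl 2-{[4-(benzyloxy)-2,6-bis(methoxymethoxy)phenyl]methyl}-4-methyl-3,5-dioxoheptanoate (mixture of stereoisomers and enol forms) | CCC(=O)C(C)C(=O)C(Cc1c(OCOC)cc(OCc2ccccc2)cc1OCOC)C(=O)OC | intermediate (not isolated)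
11 | 3-{[4-(benzyloxy)-2,6-bis(methoxymethoxy)phenyl]methyl}-6-ethyl-4-hydroxy-5-methyl-2H-pyran-2-one | CCc1oc(=O)c(Cc2c(OCOC)cc(OCc3ccccc3)cc2OCOC)c(O)c1C | intermediate
12 | 6-ethyl-4-hydroxy-3-{[4-hydroxy-2,6-bis(methoxymethoxy)phenyl]methyl}-5-methyl-2H-pyran-2-one | CCc1oc(=O)c(Cc2c(OCOC)cc(O)cc2OCOC)c(O)c1C | intermediate
13 | 3-methylbut-2-enal | CC(C)=CC=O | starting material
14 | 6-ethyl-4-hydroxy-5-methyl-3-{[2,6-bis(methoxymethoxy)-3-(3-methylbut-2-en-1-ylidene)-4-oxocyclohexa-1,5-dien-1-yl]methyl}-2H-pyran-2-one | O=C1C=C(OCOC)C(Cc2c(O)c(C)c(CC)oc2=O)=C(OCOC)C1=CC=C(C)C | intermediate (not isolated)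
15 | 3-{[5,7-bis(methoxymethoxy)-2,2-dimethyl-2H-chromen-6-yl]methyl}-6-ethyl-4-hydroxy-5-methyl-2H-pyran-2-one | CCc1oc(=O)c(Cc2c(OCOC)cc3OC(C)(C)C=Cc3c2OCOC)c(O)c1C | intermediate
16 | 3-[(5,7-dihydroxy-2,2-dimethyl-2H-chromen-6-yl)methyl]-6-ethyl-4-hydroxy-5-methyl-2H-pyran-2-one | CCc1oc(=O)c(Cc2c(O)cc3OC(C)(C)C=Cc3c2O)c(O)c1C | intermediate
17 | (S)-2-methylbutanoic acid | OC(=O)[C@@H](C)CC | starting material
18 | (S)-2-methylbutanoyl chloride | ClC(=O)[C@@H](C)CC | intermediate
19 | 3-({5,7-dihydroxy-2,2-dimethyl-8-[(2S)-2-methylbutanoyl]-2H-chromen-6-yl}methyl)-6-ethyl-4-hydroxy-5-methyl-2H-pyran-2-one | CCc1oc(=O)c(Cc2c(O)c3c(c(C(=O)[C@@H](C)CC)c2O)OC(C)(C)C=C3)c(O)c1C | target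

## Step count and least certain steps

Total steps: 11. Longest linear sequence: 10 (steps 1 to 9 and step 11); step 10 is a one-step side branch.

Step 6 (key step). The acyl donor 8 may enolise in preference to the ketone, so that ketene formation and self-condensation of the donor outrun the cross-acylation. O-acylation of the enolate and Lewis acid-induced loss of a MOM acetal are further risks.
Fallback, from 3 back to 11: the pyrone would be made first and the bridge bond last. Acylation of the dianion of methyl 3-oxopentanoate (NaH, then n-BuLi, THF) with methyl propanoate should give methyl 4-methyl-3,5-dioxoheptanoate F1. DBU in hot toluene should lactonise it to 6-ethyl-4-hydroxy-5-methyl-2H-pyran-2-one F2. A three-component reductive alkylation of F2 with aldehyde 3 and Hantzsch ester (L-proline, CH2Cl2–EtOH, rt) should then give 11.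

Step 11. The acid chloride may racemise through ketene or enol formation under the Lewis acid. Acid may also add to, or oligomerise, the chromene C3=C4 bond, and acylation may stop at oxygen.
Fallback, from 15 back to 19, with reversed polarity and no Lewis acid: iodination of the only free ring carbon of 15 (N-iodosuccinimide, MeCN, 0 °C) should give 3-{[8-iodo-5,7-bis(methoxymethoxy)-2,2-dimethyl-2H-chromen-6-yl]methyl}-6-ethyl-4-hydroxy-5-methyl-2H-pyran-2-one F3. Iodine–magnesium exchange (i-PrMgCl·LiCl, one extra equivalent for the pyrone OH, THF, −20 °C) and addition of (2S)-N-methoxy-N,2-dimethylbutanamide F4 (from 18 and N,O-dimethylhydroxylamine hydrochloride with pyridine) should give 3-({5,7-bis(methoxymethoxy)-2,2-dimethyl-8-[(2S)-2-methylbutanoyl]-2H-chromen-6-yl}methyl)-6-ethyl-4-hydroxy-5-methyl-2H-pyran-2-one F5. Acetal cleavage as in step 9 would then give 19.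

Step 8. The ring carbon of the mono-phenol may be too weakly nucleophilic, so that thermal oligomerisation of the enal wins. Loss of a MOM group at reflux would also open the way to the wrong ring closure.
Fallback, from 12 back to 15: magnesium-mediated ortho-formylation (MgCl2, Et3N, paraformaldehyde, MeCN, reflux) should give 6-ethyl-3-{[3-formyl-4-hydroxy-2,6-bis(methoxymethoxy)phenyl]methyl}-4-hydroxy-5-methyl-2H-pyran-2-one F6. Excess 2-methylprop-1-enylmagnesium bromide (THF, 0 °C) should give 6-ethyl-4-hydroxy-3-{[4-hydroxy-3-(1-hydroxy-3-methylbut-2-en-1-yl)-2,6-bis(methoxymethoxy)phenyl]methyl}-5-methyl-2H-pyran-2-one F7. On gentle warming in toluene F7 should lose water to the same ortho-quinone methide 14 and close to 15.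

Step 3. Condensation at the hindered, electron-rich aldehyde may be slow, and a second molecule of 4 may add to 5 before hydride transfer.
Fallback, from 3 back to 7, by the stepwise dialkyl malonate route: Knoevenagel condensation with dimethyl malonate (piperidine, AcOH, toluene, Dean–Stark) should give dimethyl 2-{[4-(benzyloxy)-2,6-bis(methoxymethoxy)phenyl]methylidene}propanedioate F8. Conjugate reduction (NaBH4, MeOH–THF, 0 °C) should give dimethyl 2-{[4-(benzyloxy)-2,6-bis(methoxymethoxy)phenyl]methyl}propanedioate F9. Mono-saponification (KOH, 1 equiv, MeOH, rt) would give 7.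

## Further compounds

F1 | step 6 | methyl 4-methyl-3,5-dioxoheptanoate | CCC(=O)C(C)C(=O)CC(=O)OC
F2 | step 6 | 6-ethyl-4-hydroxy-5-methyl-2H-pyran-2-one | CCc1oc(=O)cc(O)c1C
F3 | step 11 | 3-{[8-iodo-5,7-bis(methoxymethoxy)-2,2-dimethyl-2H-chromen-6-yl]methyl}-6-ethyl-4-hydroxy-5-methyl-2H-pyran-2-one | CCc1oc(=O)c(Cc2c(OCOC)c(I)c3OC(C)(C)C=Cc3c2OCOC)c(O)c1C
F4 | step 11 | (2S)-N-methoxy-N,2-dimethylbutanamide | CC[C@H](C)C(=O)N(C)OC
F5 | step 11 | 3-({5,7-bis(methoxymethoxy)-2,2-dimethyl-8-[(2S)-2-methylbutanoyl]-2H-chromen-6-yl}methyl)-6-ethyl-4-hydroxy-5-methyl-2H-pyran-2-one | CCc1oc(=O)c(Cc2c(OCOC)c(C(=O)[C@@H](C)CC)c3OC(C)(C)C=Cc3c2OCOC)c(O)c1C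
F6 | step 8 | 6-ethyl-3-{[3-formyl-4-hydroxy-2,6-bis(methoxymethoxy)phenyl]methyl}-4-hydroxy-5-methyl-2H-pyran-2-one | CCc1oc(=O)c(Cc2c(OCOC)cc(O)c(C=O)c2OCOC)c(O)c1C
F7 | step 8 | 6-ethyl-4-hydroxy-3-{[4-hydroxy-3-(1-hydroxy-3-methylbut-2-en-1-yl)-2,6-bis(methoxymethoxy)phenyl]methyl}-5-methyl-2H-pyran-2-one (racemic) | CCc1oc(=O)c(Cc2c(OCOC)cc(O)c(C(O)C=C(C)C)c2OCOC)c(O)c1C
F8 | step 3 | dimethyl 2-{[4-(benzyloxy)-2,6-bis(methoxymethoxy)phenyl]methylidene}propanedioate | COC(=O)C(=Cc1c(OCOC)cc(OCc2ccccc2)cc1OCOC)C(=O)OC
F9 | step 3 | dimethyl 2-{[4-(benzyloxy)-2,6-bis(methoxymethoxy)phenyl]methyl}propanedioate | COC(=O)C(Cc1c(OCOC)cc(OCc2ccccc2)cc1OCOC)C(=O)OC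
A1 | alternative 1 | (S)-1-(2-ethoxy-4-hydroxy-6-methoxyphenyl)-2-methylbutan-1-one | CCOc1cc(O)cc(OC)c1C(=O)[C@@H](C)CC
A2 | alternative 1 | (S)-1-ethoxy-4-methylhex-1-yn-3-one | CCOC#CC(=O)[C@@H](C)CC
A3 | alternative 1 | 1,1-dimethoxy-3-(trimethylsilyloxy)buta-1,3-diene | COC(OC)=CC(=C)O[Si](C)(C)C
A4 | alternative 1 | 6-ethyl-4-hydroxy-5-methyl-2H-pyran-2-one | CCc1oc(=O)cc(O)c1C
A5 | alternative 2 | (S)-2-methyl-1-(2,4,6-trihydroxyphenyl)butan-1-one | Oc1cc(O)c(C(=O)[C@@H](C)CC)c(O)c1
A6 | alternative 2 | 4-hydroxy-6-[(3S)-3-methyl-2-oxopentyl]-2H-pyran-2-one | O=c1cc(O)cc(CC(=O)[C@@H](C)CC)o1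
A7 | alternative 2 | (2S)-1-(5,7-dihydroxy-2,2-dimethyl-2H-chromen-8-yl)-2-methylbutan-1-one | CC[C@H](C)C(=O)c1c(O)cc(O)c2C=CC(C)(C)Oc12
A8 | alternative 3 | methyl (2Z)-3-({3-[5,7-bis(methoxymethoxy)-2,2-dimethyl-2H-chromen-6-yl]propanoyl}oxy)-2-methylpent-2-enoate | COC(=O)/C(C)=C(/CC)OC(=O)CCc1c(OCOC)cc2OC(C)(C)C=Cc2c1OCOC
A9 | alternative 3 | 3-{[5,7-bis(methoxymethoxy)-2,2-dimethyl-2H-chromen-6-yl]methyl}-6-ethyl-4-hydroxy-5-methyl-2H-pyran-2-one | CCc1oc(=O)c(Cc2c(OCOC)cc3OC(C)(C)C=Cc3c2OCOC)c(O)c1C
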